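Winter's partner charge offers intermediate A 4.32 lifetimes in the run, but that count holds just as long as partner stands at its charge.

    substrate → intermediate A (k1 = 5.1 × 10⁻⁵ /s)
    substrate + partner → intermediate B (k2 = 8.5 × 10⁻⁴ /M/s)
    partner + intermediate A → intermediate C (k3 = 2.5 × 10⁻⁴ /M/s)
    intermediate B ⇌ intermediate D (K4 = 1.3, k4 = 2.2 × 10⁻⁴ /s)
    partner + intermediate C ⇌ target (K5 = 760 /M, k5 = 3.5 × 10⁻⁴ /M/s)

| flask | substrate | partner | time |
|---|---|---|---|
| autumn | 0.050 M | 0.0120 M | 2.0 d |
| spring | 0.050 M | 0.0250 M | 2.0 d |
| dawn | 0.050 M | 0.0500 M | 2.0 d |
| winter | 0.050 M | 0.100 M | 2.0 d |
| summer | 0.050 M | 0.200 M | 2.0 d |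

1. amount of target at the end, in percent of the substrate charged for autumn, spring, dawn, winter, summer, in this order
2. the course of these numbers from the first flask to the last (rises, then falls / falls all the way / rises all the way / falls, then rises / hardly changes)

- "hardly changes" means that all values lie within two and a half points (for a concentration: within two and a half percent of the largest)
- run time (autumn): 2.0 d

**Reckoning for winter**, with P for the partner concentration:

1. One substrate molecule meets a fork. Per molecule, the path to intermediate A runs at 5.1 × 10⁻⁵ /s and the path to intermediate B at 8.50 × 10⁻⁵ /s, which is faster. So φ, the share taking the path to intermediate A (a selectivity), is 37.5% at the start.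

2. At these two start rates substrate has a half-life of 0.0590 d, shorter than the run. Intermediate A then reacts at k·P per molecule, where k is 2.5 × 10⁻⁴ /M/s, which gives 0.0900 /h at the start.

3. Partner loss slows that rate. A molecule going to intermediate B takes one partner, and one going to target takes two. This reckoning therefore counts about one partner per substrate molecule by mid-run. Mid-run partner, Pm, is then 0.0500 M, half the charge, and the rate falls by that same factor.

4. The slowing accumulates. At Pm, the survival chance s, which is e raised to −k·Pm·t, comes to 11.5%: the chance that a molecule of intermediate A outlasts the run. That is higher than the 1.33% at a standing charge.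

5. Intermediate C reacts with partner with the rate constant 3.5 × 10⁻⁴ /M/s; taken at Pm over a full run, its survival chance is 4.86%. The return from target stays small, since K·Pm for that equilibrium is 38.0. With φ held at its start value, the product of φ and the two chances of reacting gives an estimate of 31.6% target in winter.

6. In summer the start share φ is 23.1%, lower than that winter estimate. In autumn the partner charge is below the substrate charge, and even a standing charge would turn 40.5% of intermediate A into intermediate C. This reckoning therefore expects a row that rises, then falls, with no figures for the low flasks.

**The forecast** gives 0.6%, 2.7%, 12%, 27% and 24%: rises, then falls. Its winter value is lower than this reckoning's. Its ground: “Target needs two partners.”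

**The simulation** gives 0.752%, 3.32%, 12.3%, 28.7% and 24.7%, so the row rises, then falls, the course the forecast gave. At the end of winter the flask holds 5.35% intermediate A, 8.07% intermediate C and 28.7% target, so 12.7% of that branch is still intermediate A, beside the survival chance 11.5%. In autumn, partner stands at 22.3% of its charge after 1.00 d. The same survival chance at that mid-run partner is 89.1%, and the autumn branch ends with 89.2% as intermediate A.

Its constants are invented; the flask was simulated.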